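The 1,2-dioxane ring is disconnected at both C–O bonds: the peroxide carbons C3 and C6 are 1,4-related across C4–C5, so a (3E,5E)-diene plus singlet oxygen gives the ring, and C2, the CH2 next to the lactone carbonyl C1, can carry a removable silyl stereocentre. One [4+2] cycloaddition, steered anti to the C2 silyl group, forms C3–O and C6–O and sets both stereocentres; iodolactonisation across C4=C5 then closes the cis-fused γ-lactone. The precursor is a 2-(trimethylsilyl)ethyl (2R,3E,5E)-2-silyl-3,5-dienoate carrying the full C7–C16 chain, built from (R)-citronellal by two Zr-catalysed carboaluminations and an enantioselective Si–H insertion.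

Key step: step 13

Remarks on the chemistry
- Numbering used throughout: C1 lactone carbonyl, C2 α-CH2, C3 peroxy CH at the ring fusion, C4 methyl-bearing fusion carbon on the lactone oxygen, C5 ring CH2, C6 methyl-bearing peroxy carbon, C7–C16 side chain (C8 methyl branch, C11=C12, C15=C16–Ph).
- Structure check: the target is (3S,4S,6R,8R), with C2 and C7 cis on the dioxane ring. A (3E,5E)-diene places C2 and C7 outside, and a 2R silyl centre with C2–H in the diene plane puts silicon on the face opposite to the one oxygen must attack. These configurations are mutually consistent, so no structure needed correcting.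
- Ester design: the ester is 2-(trimethylsilyl)ethyl (TMSE), not a simple alkyl ester. Buffered fluoride then removes both the C2 silyl group and the ester, and no hydroxide touches the base-sensitive 3,6-dihydro-1,2-dioxine (C3–H next to O–O, peroxide β to the carbonyl).
- Diene geometry: both trisubstituted alkenes come from syn-carboalumination of alkynes, which fixes 3E and 5E; a ketone olefination would not.
- Lactone closure: iodolactonisation followed by tin hydride is used. Cobalt-hydride hydrofunctionalisation is avoided because Co(II) opens dihydrodioxines and would also attack the styrene.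
- Catalyst choice: the enantiomer of Rh2(DOSP)4 in step 12 is chosen so that the 2R silane is formed.

Step 1
Reactants: 1 (E)-5-phenylpent-4-en-1-ol; 2 1-phenyl-1H-tetrazole-5-thiol
Product: 3 1-phenyl-5-{[(4E)-5-phenylpent-4-en-1-yl]sulfanyl}-1H-tetrazole
Conditions: PPh3, DIAD, THF, 0 °C → rt
Reagents that add atoms: none
Why: Mitsunobu thioetherification: the acidic tetrazolethiol displaces the activated primary alcohol (SN2), and neither the styrene nor any stereocentre is involved.

Step 2
Reactants: 3 1-phenyl-5-{[(4E)-5-phenylpent-4-en-1-yl]sulfanyl}-1H-tetrazole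
Product: 4 1-phenyl-5-{[(4E)-5-phenylpent-4-en-1-yl]sulfonyl}-1H-tetrazole
Conditions: 30% H2O2, (NH4)6Mo7O24·4H2O (cat.), EtOH, 0 °C → rt
Reagents that add atoms: hydrogen peroxide, OO
Why: Molybdate-catalysed peroxide oxidation takes the sulfide through the sulfoxide to the sulfone, and the peroxomolybdate is not electrophilic enough to epoxidise the conjugated alkene under these conditions.

Step 3
Reactants: 5 2-(trimethylsilyl)ethanol; 6 bromoacetyl bromide
Product: 7 2-(trimethylsilyl)ethyl bromoacetate
Conditions: NaHCO3, MeCN, 0 °C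
Reagents that add atoms: none
Why: O-Acylation of the primary alcohol by the acid bromide, with bicarbonate buffering the HBr so the C–Si bond is not exposed to acid.

Step 4
Reactants: 7 2-(trimethylsilyl)ethyl bromoacetate
Product: 8 2-(trimethylsilyl)ethyl diazoacetate
Conditions: TsNHNHTs, DBU, THF, 0 °C
Reagents that add atoms: N,N'-ditosylhydrazine, Cc1ccc(cc1)S(=O)(=O)NNS(=O)(=O)c1ccc(C)cc1
Why: Fukuyama diazoacetate synthesis: N-alkylation of ditosylhydrazine by the bromoacetate, then DBU-induced loss of two sulfinate ions, gives the diazo ester.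

Step 5
Reactants: 9 (R)-citronellal
Product: 10 (3R)-3,7-dimethyloct-6-en-1-yne
Conditions: dimethyl (1-diazo-2-oxopropyl)phosphonate, K2CO3, MeOH, 0 °C → rt
Reagents that add atoms: dimethyl (1-diazo-2-oxopropyl)phosphonate, CC(=O)C(=[N+]=[N-])P(=O)(OC)OC
Why: Ohira–Bestmann (Seyferth–Gilbert) homologation turns the aldehyde into the terminal alkyne with one added carbon (C5), and the C8 stereocentre, β to the carbonyl and taken from the chiral pool, cannot epimerise.

Step 6
Reactants: 10 (3R)-3,7-dimethyloct-6-en-1-yne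
Product: 12 (4R)-4-methylhept-6-ynal, via secondary ozonide 11 (not isolated)
Conditions: O3, CH2Cl2, −78 °C (Sudan III end point); then PPh3, −78 °C → rt
Reagents that add atoms: ozone, [O-][O+]=O
Why: Ozonolysis with reductive work-up: the electron-rich trisubstituted alkene reacts with ozone far faster than the terminal alkyne, and the indicator dye marks the end point before the alkyne is attacked.

Step 7
Reactants: 4 1-phenyl-5-{[(4E)-5-phenylpent-4-en-1-yl]sulfonyl}-1H-tetrazole; 12 (4R)-4-methylhept-6-ynal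
Product: 14 (4R,7E,11E)-4-methyl-12-phenyldodeca-7,11-dien-1-yne, via potassium sulfonyl carbanion 13 (not isolated)
Conditions: 4, KHMDS, DME, −60 °C; then 12, −60 °C → rt
Reagents that add atoms: none
Why: Julia–Kocienski olefination: the pre-metalated phenyltetrazolyl sulfone adds to the unbranched aldehyde, and Smiles rearrangement with anti-elimination gives the (E)-C11=C12 alkene (K+/DME favours E); addition to the aldehyde outpaces proton transfer from the alkyne C–H.

Step 8
Reactants: 14 (4R,7E,11E)-4-methyl-12-phenyldodeca-7,11-dien-1-yne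
Product: 16 (1E,4R,7E,11E)-1-iodo-2,4-dimethyl-12-phenyldodeca-1,7,11-triene, via alkenylalane 15 (not isolated)
Conditions: Me3Al, Cp2ZrCl2 (cat.), CH2Cl2, 0 °C → rt; then I2, THF, −30 → 0 °C
Reagents that add atoms: trimethylaluminium, C[Al](C)C; iodine, II
Why: Negishi zirconium-catalysed methylalumination adds Me (to C6) and Al (to C5) syn across the terminal alkyne, and iodinolysis with retention gives the (E)-iodide that fixes the 5E geometry; internal alkenes do not carbometalate under these conditions.

Step 9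
Reactants: 16 (1E,4R,7E,11E)-1-iodo-2,4-dimethyl-12-phenyldodeca-1,7,11-triene
Product: 17 (3E,6R,9E,13E)-4,6-dimethyl-14-phenyltetradeca-3,9,13-trien-1-yne
Conditions: HC≡CMgBr, ZnBr2, THF, 0 °C; then 16, Pd(PPh3)4 (cat.), rt
Reagents that add atoms: ethynylmagnesium bromide, C#C[Mg]Br
Why: Negishi alkynylation: ethynylzinc bromide couples with the alkenyl iodide with retention of geometry and gives the terminal enyne directly, without a protected alkyne.

Step 10
Reactants: 17 (3E,6R,9E,13E)-4,6-dimethyl-14-phenyltetradeca-3,9,13-trien-1-yne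
Product: 19 (1E,3E,6R,9E,13E)-1-iodo-2,4,6-trimethyl-14-phenyltetradeca-1,3,9,13-tetraene, via dienylalane 18 (not isolated)
Conditions: Me3Al, Cp2ZrCl2 (cat.), CH2Cl2, 0 °C → rt; then I2, THF, −30 → 0 °C
Reagents that add atoms: trimethylaluminium, C[Al](C)C; iodine, II
Why: A second syn-methylalumination, a known reaction of conjugated terminal enynes, places Me on C4 and Al on C3, and iodinolysis gives the (1E,3E)-dienyl iodide with the 3E geometry fixed.

Step 11
Reactants: 19 (1E,3E,6R,9E,13E)-1-iodo-2,4,6-trimethyl-14-phenyltetradeca-1,3,9,13-tetraene; 8 2-(trimethylsilyl)ethyl diazoacetate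
Product: 20 2-(trimethylsilyl)ethyl (3E,5E,8R,11E,15E)-2-diazo-4,6,8-trimethyl-16-phenylhexadeca-3,5,11,15-tetraenoate
Conditions: Pd(PPh3)4 (cat.), Et3N, n-Bu4NBr, MeCN, rt, dark
Reagents that add atoms: none
Why: Palladium-catalysed cross-coupling of an alkenyl iodide with the C–H bond of a diazoacetate (oxidative addition, base-assisted palladation of the diazo carbon, reductive elimination) keeps both the diazo group and the alkene geometry.

Step 12
Reactants: 20 2-(trimethylsilyl)ethyl (3E,5E,8R,11E,15E)-2-diazo-4,6,8-trimethyl-16-phenylhexadeca-3,5,11,15-tetraenoate; 21 dimethylphenylsilane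
Product: 22 2-(trimethylsilyl)ethyl (2R,3E,5E,8R,11E,15E)-2-[dimethyl(phenyl)silyl]-4,6,8-trimethyl-16-phenylhexadeca-3,5,11,15-tetraenoate
Conditions: Rh2(DOSP)4 (cat.; enantiomer chosen for the 2R configuration of 22), excess 21, pentane, −78 °C, slow addition of 20; then → rt
Reagents that add atoms: none
Why: Rhodium(II)-carbenoid Si–H insertion of a donor/acceptor alkenylcarbenoid is concerted and the chiral prolinate catalyst discriminates the carbenoid faces, setting C2 as R; excess silane, low temperature and a hydrocarbon solvent suppress vinylogous and intramolecular carbenoid reactions.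

Step 13
Reactants: 22 2-(trimethylsilyl)ethyl (2R,3E,5E,8R,11E,15E)-2-[dimethyl(phenyl)silyl]-4,6,8-trimethyl-16-phenylhexadeca-3,5,11,15-tetraenoate; 23 dioxygen (as photosensitised singlet oxygen)
Product: 24 2-(trimethylsilyl)ethyl (2R)-2-[dimethyl(phenyl)silyl]-2-{(3R,6R)-4,6-dimethyl-6-[(2R,5E,9E)-2-methyl-10-phenyldeca-5,9-dien-1-yl]-3,6-dihydro-1,2-dioxin-3-yl}acetate
Conditions: O2, tetraphenylporphyrin (cat.), hν (>500 nm), CH2Cl2, −78 °C, stopped at full conversion of the diene
Reagents that add atoms: none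
Why: Proposed new method: singlet oxygen adds suprafacially to the s-cis (3E,5E)-diene in a [4+2] cycloaddition that forms C3–O and C6–O together and so closes the six-membered 3,6-dihydro-1,2-dioxine ring by cycloaddition, not by a stepwise exo or endo cyclisation. The closest known reactions are the singlet-oxygen [4+2] addition to acyclic alkyl-substituted 1,3-dienes and the anti-to-silicon attack of electrophiles and dienophiles on alkenes and dienes that carry an allylic silyl stereocentre. The relative configuration of C3 and C6 follows from the diene geometry, because the two outside groups C2 and C7 of the (3E,5E)-diene end up cis on the ring. The absolute sense at both centres is set by C2: allylic 1,3-strain with the C4 methyl holds C2–H in the diene plane, so the C–Si bond stands on one face, raises the π-donor ability by σ(C–Si)–π overlap and shields that face, and oxygen bonds to C3 and C6 on the opposite face. The step needs facial selectivity, secured by the 2R silyl centre, and cycloaddition over ene reaction at the C4 and C6 methyls and at C7–H, favoured by low temperature, an aprotic solvent and the in-plane C2–H that cannot be abstracted; the isolated C11=C12 and styrenyl alkenes react far more slowly with singlet oxygen than the trisubstituted diene.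

Step 14
Reactants: 24 2-(trimethylsilyl)ethyl (2R)-2-[dimethyl(phenyl)silyl]-2-{(3R,6R)-4,6-dimethyl-6-[(2R,5E,9E)-2-methyl-10-phenyldeca-5,9-dien-1-yl]-3,6-dihydro-1,2-dioxin-3-yl}acetate
Product: 26 2-{(3S,6R)-4,6-dimethyl-6-[(2R,5E,9E)-2-methyl-10-phenyldeca-5,9-dien-1-yl]-3,6-dihydro-1,2-dioxin-3-yl}acetic acid, via desilylated ester 25 (not isolated)
Conditions: TBAF/AcOH (1:1), THF, −20 → 0 °C; then TBAF, 0 °C → rt; AcOH work-up
Reagents that add atoms: none
Why: Fluoride cleaves the C2–Si bond of the α-silyl ester and acetic acid protonates the incipient enolate at once, faster than loss of the β-peroxy oxygen; fluoride-induced fragmentation of the 2-(trimethylsilyl)ethyl ester then frees the acid without hydroxide, and C3 and C6 are untouched.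

Step 15
Reactants: 26 2-{(3S,6R)-4,6-dimethyl-6-[(2R,5E,9E)-2-methyl-10-phenyldeca-5,9-dien-1-yl]-3,6-dihydro-1,2-dioxin-3-yl}acetic acid
Product: 27 (3R,4S,4aR,7aS)-4-iodo-3,4a-dimethyl-3-[(2R,5E,9E)-2-methyl-10-phenyldeca-5,9-dien-1-yl]-3,4,4a,7a-tetrahydrofuro[3,2-c][1,2]dioxin-6(7H)-one (iodine on C5, anti to the lactone oxygen)
Conditions: I2, NaHCO3, MeCN/H2O, 0 °C, dark; Na2S2O3 work-up
Reagents that add atoms: iodine, II
Why: Iodolactonisation: the carboxylate adds 5-exo to the iodonium ion at the tertiary C4, and because the CH2CO2− arm is tied to C3 the new C4–O bond forms on the C2 face, which sets C4 (S in the target) as the cis ring fusion with iodine anti at C5; the side-chain alkenes have no internal nucleophile and form iodonium ions only reversibly.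

Step 16
Reactants: 27 (3R,4S,4aR,7aS)-4-iodo-3,4a-dimethyl-3-[(2R,5E,9E)-2-methyl-10-phenyldeca-5,9-dien-1-yl]-3,4,4a,7a-tetrahydrofuro[3,2-c][1,2]dioxin-6(7H)-one
Product: 28 (3R,4aS,7aS)-3,4a-dimethyl-3-[(2R,5E,9E)-2-methyl-10-phenyldeca-5,9-dien-1-yl]-3,4,4a,7a-tetrahydrofuro[3,2-c][1,2]dioxin-6(7H)-one (the target; 3S,4S,6R,8R in the chain numbering)
Conditions: Bu3SnH (excess, concentrated), Et3B/air (cat.), toluene, 0 °C
Reagents that add atoms: none
Why: Radical-chain deiodination with tin hydride removes the temporary C5 stereocentre, and a high hydride concentration at low temperature lets hydrogen transfer outrun attack of the C5 radical on the ring O–O bond, which is poorly aligned for homolytic substitution inside the six-membered ring.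

Compound list
1 | (E)-5-phenylpent-4-en-1-ol | OCCC/C=C/c1ccccc1 | starting material
2 | 1-phenyl-1H-tetrazole-5-thiol | Sc1nnnn1-c1ccccc1 | starting material
3 | 1-phenyl-5-{[(4E)-5-phenylpent-4-en-1-yl]sulfanyl}-1H-tetrazole | c1ccccc1/C=C/CCCSc1nnnn1-c1ccccc1 | intermediate
4 | 1-phenyl-5-{[(4E)-5-phenylpent-4-en-1-yl]sulfonyl}-1H-tetrazole | O=S(=O)(CCC/C=C/c1ccccc1)c1nnnn1-c1ccccc1 | intermediate
5 | 2-(trimethylsilyl)ethanol | C[Si](C)(C)CCO | starting material
6 | bromoacetyl bromide | BrCC(Br)=O | starting material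
7 | 2-(trimethylsilyl)ethyl bromoacetate | C[Si](C)(C)CCOC(=O)CBr | intermediate
8 | 2-(trimethylsilyl)ethyl diazoacetate | C[Si](C)(C)CCOC(=O)C=[N+]=[N-] | intermediate
9 | (R)-citronellal | C[C@H](CCC=C(C)C)CC=O | starting material
10 | (3R)-3,7-dimethyloct-6-en-1-yne | C[C@H](CCC=C(C)C)CC#C | intermediate
11 | 3,3-dimethyl-5-[(3R)-3-methylhex-5-yn-1-yl]-1,2,4-trioxolane (secondary ozonide, not isolated) | C[C@H](CCC1OOC(C)(C)O1)CC#C | intermediate
12 | (4R)-4-methylhept-6-ynal | C[C@H](CCC=O)CC#C | intermediate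
13 | potassium salt of 4 metalated at the carbon next to sulfur (not isolated) | [K+].[CH-](CC/C=C/c1ccccc1)S(=O)(=O)c1nnnn1-c1ccccc1 | intermediate
14 | (4R,7E,11E)-4-methyl-12-phenyldodeca-7,11-dien-1-yne | C[C@H](CC/C=C/CC/C=C/c1ccccc1)CC#C | intermediate
15 | [(1E,4R,7E,11E)-2,4-dimethyl-12-phenyldodeca-1,7,11-trien-1-yl]dimethylalane (not isolated) | C[C@H](CC/C=C/CC/C=C/c1ccccc1)C/C(C)=C/[Al](C)C | intermediate
16 | (1E,4R,7E,11E)-1-iodo-2,4-dimethyl-12-phenyldodeca-1,7,11-triene | C[C@H](CC/C=C/CC/C=C/c1ccccc1)C/C(C)=C/I | intermediate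
17 | (3E,6R,9E,13E)-4,6-dimethyl-14-phenyltetradeca-3,9,13-trien-1-yne | C[C@H](CC/C=C/CC/C=C/c1ccccc1)C/C(C)=C/C#C | intermediate
18 | dimethyl[(1E,3E,6R,9E,13E)-2,4,6-trimethyl-14-phenyltetradeca-1,3,9,13-tetraen-1-yl]alane (not isolated) | C[C@H](CC/C=C/CC/C=C/c1ccccc1)C/C(C)=C/C(C)=C/[Al](C)C | intermediate
19 | (1E,3E,6R,9E,13E)-1-iodo-2,4,6-trimethyl-14-phenyltetradeca-1,3,9,13-tetraene | C[C@H](CC/C=C/CC/C=C/c1ccccc1)C/C(C)=C/C(C)=C/I | intermediate
20 | 2-(trimethylsilyl)ethyl (3E,5E,8R,11E,15E)-2-diazo-4,6,8-trimethyl-16-phenylhexadeca-3,5,11,15-tetraenoate | C[C@H](CC/C=C/CC/C=C/c1ccccc1)C/C(C)=C/C(C)=C/C(=[N+]=[N-])C(=O)OCC[Si](C)(C)C | intermediate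
21 | dimethylphenylsilane | C[SiH](C)c1ccccc1 | starting material
22 | 2-(trimethylsilyl)ethyl (2R,3E,5E,8R,11E,15E)-2-[dimethyl(phenyl)silyl]-4,6,8-trimethyl-16-phenylhexadeca-3,5,11,15-tetraenoate | C[C@H](CC/C=C/CC/C=C/c1ccccc1)C/C(C)=C/C(C)=C/[C@H](C(=O)OCC[Si](C)(C)C)[Si](C)(C)c1ccccc1 | intermediate
23 | dioxygen | O=O | starting material
24 | 2-(trimethylsilyl)ethyl (2R)-2-[dimethyl(phenyl)silyl]-2-{(3R,6R)-4,6-dimethyl-6-[(2R,5E,9E)-2-methyl-10-phenyldeca-5,9-dien-1-yl]-3,6-dihydro-1,2-dioxin-3-yl}acetate | C[C@H](CC/C=C/CC/C=C/c1ccccc1)C[C@]1(C)C=C(C)[C@H]([C@H](C(=O)OCC[Si](C)(C)C)[Si](C)(C)c2ccccc2)OO1 | intermediate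
25 | 2-(trimethylsilyl)ethyl 2-{(3S,6R)-4,6-dimethyl-6-[(2R,5E,9E)-2-methyl-10-phenyldeca-5,9-dien-1-yl]-3,6-dihydro-1,2-dioxin-3-yl}acetate (not isolated) | C[C@H](CC/C=C/CC/C=C/c1ccccc1)C[C@]1(C)C=C(C)[C@H](CC(=O)OCC[Si](C)(C)C)OO1 | intermediate
26 | 2-{(3S,6R)-4,6-dimethyl-6-[(2R,5E,9E)-2-methyl-10-phenyldeca-5,9-dien-1-yl]-3,6-dihydro-1,2-dioxin-3-yl}acetic acid | C[C@H](CC/C=C/CC/C=C/c1ccccc1)C[C@]1(C)C=C(C)[C@H](CC(=O)O)OO1 | intermediate
27 | (3R,4S,4aR,7aS)-4-iodo-3,4a-dimethyl-3-[(2R,5E,9E)-2-methyl-10-phenyldeca-5,9-dien-1-yl]-3,4,4a,7a-tetrahydrofuro[3,2-c][1,2]dioxin-6(7H)-one | C[C@H](CC/C=C/CC/C=C/c1ccccc1)C[C@]1(C)[C@@H](I)[C@]2(C)OC(=O)C[C@@H]2OO1 | intermediate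
28 | (3R,4aS,7aS)-3,4a-dimethyl-3-[(2R,5E,9E)-2-methyl-10-phenyldeca-5,9-dien-1-yl]-3,4,4a,7a-tetrahydrofuro[3,2-c][1,2]dioxin-6(7H)-one | C[C@H](CC/C=C/CC/C=C/c1ccccc1)C[C@]1(C)C[C@]2(C)OC(=O)C[C@@H]2OO1 | target

Total step count: 16. Longest linear sequence: 12 steps (steps 5–16 from (R)-citronellal; the sulfone branch, steps 1, 2 and 7–16, is equally long).

Steps most likely to fail

1. Step 13 (the proposed new method). Ene reaction at the C4 and C6 methyl groups or at C7–H, or transfer of silicon to oxygen, may outrun the cycloaddition, and the silyl centre may discriminate the two diene faces too weakly. The fallback gives up silicon control and uses the known undirected photo-oxygenation of a 3,5-dienoic acid. From 22, buffered fluoride (TBAF/AcOH, then TBAF, THF; no peroxide is present at this stage) removes both silyl groups to give (3E,5E,8R,11E,15E)-4,6,8-trimethyl-16-phenylhexadeca-3,5,11,15-tetraenoic acid F1. Photo-oxygenation of F1 (O2, tetraphenylporphyrin, hν, CH2Cl2, −78 °C), in which the less hindered C3 terminus eases the cycloaddition, should give 26 together with its ring diastereomer 2-{(3R,6S)-4,6-dimethyl-6-[(2R,5E,9E)-2-methyl-10-phenyldeca-5,9-dien-1-yl]-3,6-dihydro-1,2-dioxin-3-yl}acetic acid F2. The two are separated by preparative HPLC and the route is rejoined at 26.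

2. Step 14. Fluoride treatment may open the dihydrodioxine by base-induced processes: loss of the C3–O bond by β-elimination from C2 when the C–Si bond breaks, or Kornblum–DeLaMare cleavage at C3–H while the ester is removed. The fallback keeps fluoride away from the monocyclic peroxide and moves C–Si cleavage to the bicyclic lactone, where a retro-oxa-Michael opening can only re-close to the same cis-fused ring. From 24, trimethyltin hydroxide (1,2-dichloroethane, 60 °C), a hydrolysis reagent tolerated by strongly base-labile groups, gives (2R)-2-[dimethyl(phenyl)silyl]-2-{(3R,6R)-4,6-dimethyl-6-[(2R,5E,9E)-2-methyl-10-phenyldeca-5,9-dien-1-yl]-3,6-dihydro-1,2-dioxin-3-yl}acetic acid F3; if silicon is lost as well, 26 results and the main route resumes. Iodolactonisation of F3 (I2, NaHCO3, MeCN/H2O, 0 °C) gives the C2-(R)-dimethyl(phenyl)silyl derivative of iodolactone 27, F4. Tin hydride (Bu3SnH, Et3B/air, toluene, 0 °C) gives the C2-(R)-dimethyl(phenyl)silyl derivative of 28, F5. Buffered fluoride (TBAF/AcOH, THF, 0 °C) then replaces silicon by hydrogen and gives 28.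

3. Step 11. The dienyl diazo ester may decompose under the coupling conditions (electrocyclisation to a pyrazole, palladium-carbene pathways), or the hindered dienyl iodide may couple too slowly. The fallback separates C–C bond formation from diazo formation. From 19, palladium-catalysed coupling with the Reformatsky reagent made from 7 and zinc (Pd(dba)2/Q-Phos, THF, rt) gives 2-(trimethylsilyl)ethyl (3E,5E,8R,11E,15E)-4,6,8-trimethyl-16-phenylhexadeca-3,5,11,15-tetraenoate F6. Regitz diazo transfer onto this β,γ-unsaturated ester (p-acetamidobenzenesulfonyl azide, DBU, MeCN, 0 °C) gives 20, where the route is rejoined.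

Further compounds
F1 | step 13 | (3E,5E,8R,11E,15E)-4,6,8-trimethyl-16-phenylhexadeca-3,5,11,15-tetraenoic acid | C[C@H](CC/C=C/CC/C=C/c1ccccc1)C/C(C)=C/C(C)=C/CC(=O)O
F2 | step 13 | 2-{(3R,6S)-4,6-dimethyl-6-[(2R,5E,9E)-2-methyl-10-phenyldeca-5,9-dien-1-yl]-3,6-dihydro-1,2-dioxin-3-yl}acetic acid | C[C@H](CC/C=C/CC/C=C/c1ccccc1)C[C@@]1(C)C=C(C)[C@@H](CC(=O)O)OO1
F3 | step 14 | (2R)-2-[dimethyl(phenyl)silyl]-2-{(3R,6R)-4,6-dimethyl-6-[(2R,5E,9E)-2-methyl-10-phenyldeca-5,9-dien-1-yl]-3,6-dihydro-1,2-dioxin-3-yl}acetic acid | C[C@H](CC/C=C/CC/C=C/c1ccccc1)C[C@]1(C)C=C(C)[C@H]([C@H](C(=O)O)[Si](C)(C)c2ccccc2)OO1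
F4 | step 14 | C2-(R)-dimethyl(phenyl)silyl derivative of iodolactone 27 | C[C@H](CC/C=C/CC/C=C/c1ccccc1)C[C@]1(C)[C@@H](I)[C@]2(C)OC(=O)[C@H]([Si](C)(C)c3ccccc3)[C@@H]2OO1
F5 | step 14 | C2-(R)-dimethyl(phenyl)silyl derivative of 28 | C[C@H](CC/C=C/CC/C=C/c1ccccc1)C[C@]1(C)C[C@]2(C)OC(=O)[C@H]([Si](C)(C)c3ccccc3)[C@@H]2OO1
F6 | step 11 | 2-(trimethylsilyl)ethyl (3E,5E,8R,11E,15E)-4,6,8-trimethyl-16-phenylhexadeca-3,5,11,15-tetraenoate | C[C@H](CC/C=C/CC/C=C/c1ccccc1)C/C(C)=C/C(C)=C/CC(=O)OCC[Si](C)(C)C
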